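(The runs are simulated on assumed constants.)

No rate constant of this flask is given, so the reckoning starts from the earlier runs, laid on one time axis.

| setting | maple | larch | elm | flask |
|---|---|---|---|---|
| substrate | 0.30 M | 0.30 M | 0.45 M | 0.30 M |
| catalyst | 2.5 mol% | 3.8 mol% | 5 mol% | 5 mol% |
| remark | run made earlier | run made earlier | run made earlier |  |
| time |  |  |  | 3.0 h |

| run | time / min | target / % | isomer of the product / % |
|---|---|---|---|
| maple | 8.00 | 18.6 | 25.5 |
| maple | 15.0 | 18.6 | 35.9 |
| maple | 30.0 | 19.4 | 43.3 |
| maple | 60.0 | 19.1 | 44.2 |
| maple | 120 | 15.0 | 47.1 |
| larch | 20.0 | 17.5 | 42.2 |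
| larch | 40.0 | 18.3 | 46.6 |
| larch | 60.0 | 17.3 | 45.6 |
| larch | 80.0 | 17.7 | 45.2 |
| larch | 120 | 17.6 | 45.9 |
| elm | 8.00 | 19.6 | 41.5 |
| elm | 15.0 | 18.7 | 45.3 |
| elm | 30.0 | 16.1 | 46.8 |
| elm | 60.0 | 18.5 | 47.9 |
| elm | 120 | 18.2 | 45.8 |

(each reading ± 1 percentage point)

* share of target in target plus isomer of the product at 8.0 s
* share of target in target plus isomer of the product at 4.0 min
* share of target in target plus isomer of the product at 3.0 h



Take the main step first: substrate gives target, and with that step by itself the share of target stands at 100%. Add a step that makes isomer, and the share falls with time, as the runs show. If that step also runs on catalyst, a flask's time counts in proportion to its [catalyst].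

f = [catalyst] / [catalyst] of maple = 2.00

This clock factor, a flask's [catalyst] over maple's, turns a flask's time into maple time. Elm has a factor of 3.00, so its 8.00 min reading stands at maple 24.0 min; its isomer, 41.5%, lies between maple's 35.9% and 43.3%, which bracket that time.

Add the remaining steps, the ways back, and the readings level off: kinetic control gives way to thermodynamic control. My reckoning for this flask:

4.0 min × f = 8.00 min of maple, whose reading there gives a share of 42.2%

3.0 h × f = 360 min, the same as elm at 120 min, whose share is 28.4%

8.0 s × f = 16.0 s, earlier than maple's first reading by a factor of 30.0, so the reckoning says no more than a share above 42.2%.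

The forecast gives 62% (42% to 90%), 41% (36% to 46%) and 28% (26% to 30%); its middle value prints 41% against my 42.2%. For 8.0 s its ground is: “The share falls with time, so the target is favoured early”.

The flask gives 53.0%, 42.6% and 27.8%: the forecast's early share is 9 percentage points too high, and its other two are within tolerance.

    isomer of the product + catalyst ⇌ substrate + catalyst, rate k1*[catalyst]*[isomer of the product] forward; the back reaction follows from the equilibrium constant (k = 0.0960 /M/s)
    substrate + catalyst ⇌ target + catalyst, rate k2*[substrate]*[catalyst] forward; the back reaction follows from the equilibrium constant (K = 0.472, k = 0.135 /M/s)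
    target + catalyst ⇌ isomer of the product + catalyst, rate k3*[catalyst]*[target] forward; the back reaction follows from the equilibrium constant (K = 2.60, k = 0.0550 /M/s)

On maple's axis, the flask's forward half-lives, the way back not counted, are 28.0 min for target and 16.0 min for isomer, both shorter than the 360 min of the run . At 3.00 h the flask holds 37.0% substrate, 17.5% target and 45.5% isomer, and a reading ten times later shows the same. The neighbour with 3 mol% catalyst has a factor of 1.20, so its 4.0 min is maple 4.80 min, before maple's first reading, which points to a share above 42.2%. Computed, it is 46.5%.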